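**Retrosynthetic overview**
- The target is unmasked last by acid from a bis-MOM, TBS-protected keto acid. The aryl ketone comes from a Weinreb amide and ortho-lithiated 1,4-bis(methoxymethoxy)benzene, and the C3 side chain from a Negishi coupling of a ring vinyl bromide with a homoallylic zinc reagent.
- The strategy rests on the allylic ether unit O1–C2H2–C3(R)=C4H of the 2,5,6,7-tetrahydrooxepine, which sits next to the fully substituted ether carbon C7. C3 is treated as one carbon inserted into the enol ether C=C of a 3,4-dihydro-2H-pyran (dibromocarbene addition, then silver-assisted cyclopropyl-to-allyl opening that leaves Br on C3).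
- The dihydropyran comes from a δ-hydroxy aldehyde (ozonolysis of a pentenyl chain, lactol closure by the tertiary alcohol, dehydration), so the C7–O1 bond is never made by O-alkylation. C7 (S) is set by a Mukaiyama aldol on an α-keto ester catalysed by Cu(OTf)2 and a tert-butyl bis(oxazoline) ligand.
- Ring order: six-membered lactol and dihydropyran, then the fused dibromocyclopropane, then ring expansion to the oxepine; the arene is attached last.

Key step: step 8

Remark: the oxepine is numbered O1, C2 (CH2), C3 (side-chain carbon), C4 (=CH), C5, C6, C7 (quaternary) throughout. The (S,S) enantiomer of the tert-butyl bis(oxazoline) ligand is assumed to deliver the (S) carbinol, as it does with pyruvate esters; its antipode would be used otherwise.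

**Route**

Step 1
Reactants: 1 5-bromopent-1-ene; 2 dimethyl oxalate
Product: 4 methyl 2-oxohept-6-enoate, via pent-4-enylmagnesium bromide 3 (not isolated)
Conditions: Mg, THF, 40 °C; then added to 2 (1.5 equiv), THF/Et2O, −78 °C; 1 M HCl quench
Reagents that add atoms: none
Why: the Grignard reagent adds once to dimethyl oxalate held in excess at −78 °C because the magnesium hemiketal alkoxide persists until the acidic quench, a standard monoacylation route to α-keto esters.

Step 2
Reactants: 5 S-tert-butyl thioacetate
Product: 7 tert-butyl 1-(trimethylsilyloxy)ethenyl sulfide, via lithium enolate 6 (not isolated)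
Conditions: LiN(i-Pr)2, THF, −78 °C; then Me3SiCl, −78 °C → rt; distillation
Reagents that add atoms: chlorotrimethylsilane C[Si](C)(C)Cl
Why: kinetic deprotonation of the thioester and O-silylation of its lithium enolate is the standard preparation of a silyl ketene thioacetal for Mukaiyama aldol chemistry.

Step 3
Reactants: 4 methyl 2-oxohept-6-enoate; 7 tert-butyl 1-(trimethylsilyloxy)ethenyl sulfide
Product: 9 methyl (S)-2-[2-(tert-butylsulfanyl)-2-oxoethyl]-2-hydroxyhept-6-enoate, via trimethylsilyl ether 8 (not isolated)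
Conditions: Cu(OTf)2 (10 mol %), (S,S)-t-Bu-box [2,2'-isopropylidenebis((4S)-4-tert-butyl-2-oxazoline)] (11 mol %), THF, −78 °C; then 1 M HCl, THF, rt
Reagents that add atoms: none
Why: enantioselective Mukaiyama aldol addition in which the keto ester chelates Cu(OTf)2 (divalent copper) through its two vicinal carbonyl oxygens, a tert-butyl group of the ligand shields the re face of the ketone and the enolsilane should add to the si face to set the tertiary carbinol (the later C7) as (S), the silyl ether being cleaved in the acidic work-up.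

Step 4
Reactants: 9 methyl (S)-2-[2-(tert-butylsulfanyl)-2-oxoethyl]-2-hydroxyhept-6-enoate
Product: 10 methyl (S)-2-hydroxy-2-{2-[methoxy(methyl)amino]-2-oxoethyl}hept-6-enoate
Conditions: MeNHOMe (free base, 3 equiv), AgO2CCF3 (1.5 equiv), THF, 0 °C → rt
Reagents that add atoms: N,O-dimethylhydroxylamine CNOC
Why: thiophilic activation of the S-tert-butyl thioester by AgO2CCF3 (monovalent silver) makes it an acylating agent for the amine at room temperature while the methyl ester, the alkene and the tertiary alcohol are left alone, a known silver-assisted thioester aminolysis.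

Step 5
Reactants: 10 methyl (S)-2-hydroxy-2-{2-[methoxy(methyl)amino]-2-oxoethyl}hept-6-enoate
Product: 13 methyl (2S)-6-hydroxy-2-{2-[methoxy(methyl)amino]-2-oxoethyl}tetrahydro-2H-pyran-2-carboxylate (both anomers), via secondary ozonide 11 (not isolated), via hydroxy aldehyde 12 (not isolated)
Conditions: O3, CH2Cl2, −78 °C; then PPh3, −78 °C → rt
Reagents that add atoms: ozone [O-][O+]=O
Why: ozonolysis of the only alkene followed by reductive work-up gives the δ-hydroxy aldehyde, which closes spontaneously by 6-exo-trig addition of the tertiary hydroxyl to the aldehyde, so the C7–O1 bond arises by lactolisation and not by O-alkylation.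

Step 6
Reactants: 13 methyl (2S)-6-hydroxy-2-{2-[methoxy(methyl)amino]-2-oxoethyl}tetrahydro-2H-pyran-2-carboxylate
Product: 15 methyl (S)-2-{2-[methoxy(methyl)amino]-2-oxoethyl}-3,4-dihydro-2H-pyran-2-carboxylate, via 6-O-mesyl lactol 14 (not isolated)
Conditions: MsCl, Et3N (excess), CH2Cl2, 0 °C → 40 °C
Reagents that add atoms: none
Why: mesylation of the anomeric hydroxyl and amine-mediated elimination through the oxocarbenium ion is a standard lactol-to-enol-ether dehydration, and the double bond can only form between C5 and C6 of the pyran because the anomeric carbon has no other hydrogen-bearing neighbour.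

Step 7
Reactants: 15 methyl (S)-2-{2-[methoxy(methyl)amino]-2-oxoethyl}-3,4-dihydro-2H-pyran-2-carboxylate
Product: 16 methyl (3S)-7,7-dibromo-3-{2-[methoxy(methyl)amino]-2-oxoethyl}-2-oxabicyclo[4.1.0]heptane-3-carboxylate (cis-fused; both ring-fusion diastereomers)
Conditions: CHBr3, 50% aq NaOH, BnEt3NCl (cat.), CH2Cl2, 0 °C → rt
Reagents that add atoms: bromoform BrC(Br)Br
Why: dibromocarbene generated at the phase boundary adds in a concerted cis [2+1] fashion to the electron-rich enol ether, the only nucleophilic alkene present, while the ester on the quaternary carbon and the Weinreb amide are expected to resist the two-phase hydroxide, and the mixture at the ring fusion is of no consequence.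

Step 8
Reactants: 16 methyl (3S)-7,7-dibromo-3-{2-[methoxy(methyl)amino]-2-oxoethyl}-2-oxabicyclo[4.1.0]heptane-3-carboxylate
Product: 18 methyl (7S)-2-acetoxy-3-bromo-7-{2-[methoxy(methyl)amino]-2-oxoethyl}-2,5,6,7-tetrahydrooxepine-7-carboxylate (both C2 epimers), via oxocarbenium acetate 17 (not isolated)
Conditions: AgOAc (2 equiv), NaOAc, toluene, 90 °C, dark
Reagents that add atoms: AgOAc CC(=O)[O-].[Ag+]
Why: AgOAc (monovalent silver) pulls off the endo bromide (the one cis to the pyran ring bonds) while the cyclopropane bond between the two ring-fusion carbons breaks in a concerted disrotatory two-electron electrocyclic opening that turns the ring carbons inward, giving the cis 2-bromoallyl cation inside a seven-membered ring as its acetate ion pair 17, stabilised as an oxocarbenium ion by the lone pair of O1, and the acetate then adds at C2. The closest known reaction type is the silver-assisted cyclopropyl-to-allyl ring expansion of gem-dibromocyclopropanes fused to dihydropyrans and glycals, which gives 2-acyloxy-3-bromo-oxepines. No ring is closed by bond formation: the oxepine arises by ring expansion, through cleavage of the bond common to the three- and six-membered rings, so neither a seven-membered cyclisation nor an O-alkylation of the hindered tertiary alcohol is required. The only new stereocentre, the acetal carbon C2, is not controlled (both epimers are expected) and is erased in step 9, C7 is not one of the three reacting carbons and keeps its configuration, and both ring-fusion diastereomers of 16 converge on the same cation. The step needs loss of the endo and not the exo bromide, which the cis ring fusion enforces because only that mode places a cis allyl unit in a ring of this size, and it needs acetate capture at C2 and not C4, which the oxocarbenium character of O1=C2 secures; the bromine kept on C3 marks the site for the side chain.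

Step 9
Reactants: 18 methyl (7S)-2-acetoxy-3-bromo-7-{2-[methoxy(methyl)amino]-2-oxoethyl}-2,5,6,7-tetrahydrooxepine-7-carboxylate
Product: 20 methyl (S)-3-bromo-7-{2-[methoxy(methyl)amino]-2-oxoethyl}-2,5,6,7-tetrahydrooxepine-7-carboxylate, via oxocarbenium triflate 19 (not isolated)
Conditions: Et3SiH (3 equiv), Me3SiOTf (0.3 equiv), CH2Cl2, −78 → 0 °C
Reagents that add atoms: none
Why: the silyl triflate ionises the acetal acetate to the oxocarbenium triflate 19 and Et3SiH delivers hydride to its C2 terminus, a Ferrier-type ionic hydrogenation that removes the acetal stereocentre and leaves the O1–C2H2–C3(Br)=C4H unit with the vinyl bromide intact.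

Step 10
Reactants: 21 5-bromo-2-methylpent-2-ene
Product: 22 (E)-5-bromo-2-methylpent-2-en-1-ol
Conditions: SeO2 (0.3 equiv), t-BuOOH (70% aq, 2 equiv), CH2Cl2, 0 °C → rt
Reagents that add atoms: tert-butyl hydroperoxide CC(C)(C)OO
Why: allylic oxidation catalysed by SeO2 with the hydroperoxide as terminal oxidant (ene reaction, then [2,3]-sigmatropic shift) occurs on a trisubstituted alkene with a gem-dimethyl terminus selectively at the methyl group trans to the chain and so should give the (E)-allylic alcohol.

Step 11
Reactants: 22 (E)-5-bromo-2-methylpent-2-en-1-ol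
Product: 23 (E)-[(5-bromo-2-methylpent-2-en-1-yl)oxy](tert-butyl)dimethylsilane
Conditions: TBSCl, imidazole, CH2Cl2, 0 °C → rt
Reagents that add atoms: tert-butyldimethylsilyl chloride CC(C)(C)[Si](C)(C)Cl
Why: standard silylation of a primary allylic alcohol, which masks the hydroxyl for the organozinc and organolithium steps.

Step 12
Reactants: 23 (E)-[(5-bromo-2-methylpent-2-en-1-yl)oxy](tert-butyl)dimethylsilane
Product: 24 (E)-tert-butyl[(5-iodo-2-methylpent-2-en-1-yl)oxy]dimethylsilane
Conditions: NaI, acetone, reflux
Reagents that add atoms: NaI [Na+].[I-]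
Why: Finkelstein exchange, driven by precipitation of NaBr from acetone, provides the primary iodide that inserts zinc readily.

Step 13
Reactants: 20 methyl (S)-3-bromo-7-{2-[methoxy(methyl)amino]-2-oxoethyl}-2,5,6,7-tetrahydrooxepine-7-carboxylate; 24 (E)-tert-butyl[(5-iodo-2-methylpent-2-en-1-yl)oxy]dimethylsilane
Product: 26 methyl (S,E)-3-[5-(tert-butyldimethylsilyloxy)-4-methylpent-3-en-1-yl]-7-{2-[methoxy(methyl)amino]-2-oxoethyl}-2,5,6,7-tetrahydrooxepine-7-carboxylate, via alkylzinc iodide 25 (not isolated)
Conditions: 24, Zn dust (activated by Me3SiCl and BrCH2CH2Br), LiCl, THF, 40 °C; then 20, PdCl2(dppf) (5 mol %), THF/DMA, 50 °C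
Reagents that add atoms: none
Why: Negishi coupling in which the alkylzinc iodide transmetalates to the alkenyl-PdBr(dppf) complex formed from 20 and the zerovalent palladium released from PdCl2(dppf) (divalent palladium precatalyst), the wide bite angle of dppf favouring reductive elimination over β-hydride elimination, while the ester, Weinreb amide and silyl ether tolerate the organozinc and the ring alkene geometry is fixed by the ring.

Step 14
Reactants: 26 methyl (S,E)-3-[5-(tert-butyldimethylsilyloxy)-4-methylpent-3-en-1-yl]-7-{2-[methoxy(methyl)amino]-2-oxoethyl}-2,5,6,7-tetrahydrooxepine-7-carboxylate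
Product: 28 (S,E)-3-[5-(tert-butyldimethylsilyloxy)-4-methylpent-3-en-1-yl]-7-{2-[methoxy(methyl)amino]-2-oxoethyl}-2,5,6,7-tetrahydrooxepine-7-carboxylic acid, via sodium carboxylate 27 (not isolated)
Conditions: 2 M aq NaOH (3 equiv), THF/MeOH, 0 °C → rt; then cold 0.5 M HCl to pH 4
Reagents that add atoms: NaOH [Na+].[OH-]
Why: hydroxide saponifies the α-alkoxy methyl ester while the Weinreb amide and the silyl ether are inert at room temperature, and the step is placed here because no ketone is yet present that could drive β-elimination of the ring oxygen.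

Step 15
Reactants: 29 hydroquinone
Product: 30 1,4-bis(methoxymethoxy)benzene
Conditions: MOMCl, i-Pr2NEt, CH2Cl2, 0 °C → rt
Reagents that add atoms: chloromethyl methyl ether COCCl
Why: double O-alkylation of the phenols gives acetal ethers that both protect the hydroquinone and direct ortho-lithiation.

Step 16
Reactants: 28 (S,E)-3-[5-(tert-butyldimethylsilyloxy)-4-methylpent-3-en-1-yl]-7-{2-[methoxy(methyl)amino]-2-oxoethyl}-2,5,6,7-tetrahydrooxepine-7-carboxylic acid; 30 1,4-bis(methoxymethoxy)benzene
Product: 34 (S,E)-7-{2-[2,5-bis(methoxymethoxy)phenyl]-2-oxoethyl}-3-[5-(tert-butyldimethylsilyloxy)-4-methylpent-3-en-1-yl]-2,5,6,7-tetrahydrooxepine-7-carboxylic acid, via aryllithium 31 (not isolated), via lithium carboxylate 32 (not isolated), via lithium hemiaminal 33 (not isolated)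
Conditions: 30 (3.3 equiv), n-BuLi (3.0 equiv), THF, 0 °C; then 28, THF, −78 → −40 °C; cold 0.5 M HCl to pH 4
Reagents that add atoms: none
Why: directed ortho-lithiation of 30 gives the aryllithium, whose first equivalent converts the acid into its lithium carboxylate (inert to further attack at −78 °C) and whose next equivalent adds to the Weinreb amide to give a stable chelated tetrahedral adduct that releases the aryl ketone only on the acidic quench, so neither over-addition nor base-induced opening of a β-alkoxy ketone can occur.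

Step 17
Reactants: 34 (S,E)-7-{2-[2,5-bis(methoxymethoxy)phenyl]-2-oxoethyl}-3-[5-(tert-butyldimethylsilyloxy)-4-methylpent-3-en-1-yl]-2,5,6,7-tetrahydrooxepine-7-carboxylic acid
Product: 35 (S,E)-7-[2-(2,5-dihydroxyphenyl)-2-oxoethyl]-3-(5-hydroxy-4-methylpent-3-en-1-yl)-2,5,6,7-tetrahydrooxepine-7-carboxylic acid (CNP0570804.2)
Conditions: 3 M aq HCl, THF, rt → 40 °C
Reagents that add atoms: none
Why: aqueous acid hydrolyses the two aryl methoxymethyl acetals and the primary silyl ether in one operation, and acid is chosen over base because the β-alkoxy ketone would undergo retro-oxa-Michael ring opening under basic conditions, C7 and both alkenes being untouched.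

**Compound list**
1 | 5-bromopent-1-ene | C=CCCCBr | starting material
2 | dimethyl oxalate | COC(=O)C(=O)OC | starting material
3 | pent-4-enylmagnesium bromide | C=CCCC[Mg]Br | intermediate (not isolated)
4 | methyl 2-oxohept-6-enoate | C=CCCCC(=O)C(=O)OC | intermediate
5 | S-tert-butyl thioacetate | CC(=O)SC(C)(C)C | starting material
6 | lithium 1-(tert-butylsulfanyl)ethenolate | C=C(O[Li])SC(C)(C)C | intermediate (not isolated)
7 | tert-butyl 1-(trimethylsilyloxy)ethenyl sulfide | C=C(O[Si](C)(C)C)SC(C)(C)C | intermediate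
8 | methyl (S)-2-[2-(tert-butylsulfanyl)-2-oxoethyl]-2-(trimethylsilyloxy)hept-6-enoate | C=CCCC[C@](CC(=O)SC(C)(C)C)(C(=O)OC)O[Si](C)(C)C | intermediate (not isolated)
9 | methyl (S)-2-[2-(tert-butylsulfanyl)-2-oxoethyl]-2-hydroxyhept-6-enoate | C=CCCC[C@](CC(=O)SC(C)(C)C)(C(=O)OC)O | intermediate
10 | methyl (S)-2-hydroxy-2-{2-[methoxy(methyl)amino]-2-oxoethyl}hept-6-enoate | C=CCCC[C@](CC(=O)N(C)OC)(C(=O)OC)O | intermediate
11 | secondary ozonide (1,2,4-trioxolane) of 10 | C1OOC(O1)CCC[C@](CC(=O)N(C)OC)(C(=O)OC)O | intermediate (not isolated)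
12 | methyl (S)-2-hydroxy-2-{2-[methoxy(methyl)amino]-2-oxoethyl}-6-oxohexanoate | O=CCCC[C@](CC(=O)N(C)OC)(C(=O)OC)O | intermediate (not isolated)
13 | methyl (2S)-6-hydroxy-2-{2-[methoxy(methyl)amino]-2-oxoethyl}tetrahydro-2H-pyran-2-carboxylate (both anomers) | OC1CCC[C@](CC(=O)N(C)OC)(C(=O)OC)O1 | intermediate
14 | methyl (2S)-6-(methanesulfonyloxy)-2-{2-[methoxy(methyl)amino]-2-oxoethyl}tetrahydro-2H-pyran-2-carboxylate | CS(=O)(=O)OC1CCC[C@](CC(=O)N(C)OC)(C(=O)OC)O1 | intermediate (not isolated)
15 | methyl (S)-2-{2-[methoxy(methyl)amino]-2-oxoethyl}-3,4-dihydro-2H-pyran-2-carboxylate | C1=CCC[C@](CC(=O)N(C)OC)(C(=O)OC)O1 | intermediate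
16 | methyl (3S)-7,7-dibromo-3-{2-[methoxy(methyl)amino]-2-oxoethyl}-2-oxabicyclo[4.1.0]heptane-3-carboxylate (cis-fused, both ring-fusion diastereomers) | BrC1(Br)C2CC[C@](CC(=O)N(C)OC)(C(=O)OC)OC12 | intermediate
17 | (7S)-3-bromo-7-(methoxycarbonyl)-7-{2-[methoxy(methyl)amino]-2-oxoethyl}-6,7-dihydro-5H-oxepin-1-ium acetate (2-bromoallyl oxocarbenium ion pair) | BrC1=CCC[C@](CC(=O)N(C)OC)(C(=O)OC)[O+]=C1.CC(=O)[O-] | intermediate (not isolated)
18 | methyl (7S)-2-acetoxy-3-bromo-7-{2-[methoxy(methyl)amino]-2-oxoethyl}-2,5,6,7-tetrahydrooxepine-7-carboxylate (both C2 epimers) | BrC1=CCC[C@](CC(=O)N(C)OC)(C(=O)OC)OC1OC(C)=O | intermediate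
19 | (7S)-3-bromo-7-(methoxycarbonyl)-7-{2-[methoxy(methyl)amino]-2-oxoethyl}-6,7-dihydro-5H-oxepin-1-ium trifluoromethanesulfonate (2-bromoallyl oxocarbenium ion pair) | BrC1=CCC[C@](CC(=O)N(C)OC)(C(=O)OC)[O+]=C1.[O-]S(=O)(=O)C(F)(F)F | intermediate (not isolated)
20 | methyl (S)-3-bromo-7-{2-[methoxy(methyl)amino]-2-oxoethyl}-2,5,6,7-tetrahydrooxepine-7-carboxylate | BrC1=CCC[C@](CC(=O)N(C)OC)(C(=O)OC)OC1 | intermediate
21 | 5-bromo-2-methylpent-2-ene | CC(C)=CCCBr | starting material
22 | (E)-5-bromo-2-methylpent-2-en-1-ol | C/C(=C\CCBr)CO | intermediate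
23 | (E)-[(5-bromo-2-methylpent-2-en-1-yl)oxy](tert-butyl)dimethylsilane | C/C(=C\CCBr)CO[Si](C)(C)C(C)(C)C | intermediate
24 | (E)-tert-butyl[(5-iodo-2-methylpent-2-en-1-yl)oxy]dimethylsilane | C/C(=C\CCI)CO[Si](C)(C)C(C)(C)C | intermediate
25 | (E)-[5-(tert-butyldimethylsilyloxy)-4-methylpent-3-en-1-yl]zinc iodide | C/C(=C\CC[Zn]I)CO[Si](C)(C)C(C)(C)C | intermediate (not isolated)
26 | methyl (S,E)-3-[5-(tert-butyldimethylsilyloxy)-4-methylpent-3-en-1-yl]-7-{2-[methoxy(methyl)amino]-2-oxoethyl}-2,5,6,7-tetrahydrooxepine-7-carboxylate | C/C(=C\CCC1=CCC[C@](CC(=O)N(C)OC)(C(=O)OC)OC1)CO[Si](C)(C)C(C)(C)C | intermediate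
27 | sodium (S,E)-3-[5-(tert-butyldimethylsilyloxy)-4-methylpent-3-en-1-yl]-7-{2-[methoxy(methyl)amino]-2-oxoethyl}-2,5,6,7-tetrahydrooxepine-7-carboxylate | C/C(=C\CCC1=CCC[C@](CC(=O)N(C)OC)(C(=O)[O-])OC1)CO[Si](C)(C)C(C)(C)C.[Na+] | intermediate (not isolated)
28 | (S,E)-3-[5-(tert-butyldimethylsilyloxy)-4-methylpent-3-en-1-yl]-7-{2-[methoxy(methyl)amino]-2-oxoethyl}-2,5,6,7-tetrahydrooxepine-7-carboxylic acid | C/C(=C\CCC1=CCC[C@](CC(=O)N(C)OC)(C(=O)O)OC1)CO[Si](C)(C)C(C)(C)C | intermediate
29 | hydroquinone | Oc1ccc(O)cc1 | starting material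
30 | 1,4-bis(methoxymethoxy)benzene | COCOc1ccc(OCOC)cc1 | intermediate
31 | [2,5-bis(methoxymethoxy)phenyl]lithium | COCOc1ccc(OCOC)c([Li])c1 | intermediate (not isolated)
32 | lithium (S,E)-3-[5-(tert-butyldimethylsilyloxy)-4-methylpent-3-en-1-yl]-7-{2-[methoxy(methyl)amino]-2-oxoethyl}-2,5,6,7-tetrahydrooxepine-7-carboxylate | C/C(=C\CCC1=CCC[C@](CC(=O)N(C)OC)(C(=O)O[Li])OC1)CO[Si](C)(C)C(C)(C)C | intermediate (not isolated)
33 | dilithium salt of the tetrahedral adduct of 32 and 31 (lithium hemiaminal, lithium carboxylate; new carbinol centre undefined) | C/C(=C\CCC1=CCC[C@](CC(O[Li])(N(C)OC)c2cc(OCOC)ccc2OCOC)(C(=O)O[Li])OC1)CO[Si](C)(C)C(C)(C)C | intermediate (not isolated)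
34 | (S,E)-7-{2-[2,5-bis(methoxymethoxy)phenyl]-2-oxoethyl}-3-[5-(tert-butyldimethylsilyloxy)-4-methylpent-3-en-1-yl]-2,5,6,7-tetrahydrooxepine-7-carboxylic acid | C/C(=C\CCC1=CCC[C@](CC(=O)c2cc(OCOC)ccc2OCOC)(C(=O)O)OC1)CO[Si](C)(C)C(C)(C)C | intermediate
35 | (S,E)-7-[2-(2,5-dihydroxyphenyl)-2-oxoethyl]-3-(5-hydroxy-4-methylpent-3-en-1-yl)-2,5,6,7-tetrahydrooxepine-7-carboxylic acid (CNP0570804.2) | C/C(=C\CCC1=CCC[C@](CC(=O)c2cc(O)ccc2O)(C(=O)O)OC1)CO | target

**Step count**
Total steps: 17. Longest linear sequence: 12 steps (steps 1, 3, 4, 5, 6, 7, 8, 9, 13, 14, 16, 17).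

**Steps most likely to fail**

Step 16 (aryllithium acylation of the carboxylate-bearing Weinreb amide). The aryllithium may deprotonate next to the amide carbonyl and expel the ring oxygen, the addition may stall on a poorly soluble lithium carboxylate, or the carboxylate itself may be attacked. The fallback sets out from 28 and masks the acid covalently instead of as a salt. Esterification with Boc2O, DMAP (cat.) and t-BuOH should give the tert-butyl ester F1. Addition of aryllithium 31 (1.3 equiv, THF, −78 °C) should pass through the lithium hemiaminal F2 and give, after a mild acidic quench, the tert-butyl keto ester F3, the hindered tert-butyl ester being inert to the aryllithium at this temperature. Treatment of F3 with CF3CO2H/CH2Cl2/H2O (0 °C → rt, anisole as cation scavenger) would then remove the tert-butyl ester, both methoxymethyl ethers and the silyl ether together, and the route comes back at target 35.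

Step 17 (global acidic deprotection). The acid needed to cleave the aryl methoxymethyl ethers may also promote β-elimination across C7–O1 (ring opening to an aroylacrylic acid, or re-closure by the ortho phenol to a chromanone) and ionisation of the allylic C–O bonds. The fallback sets out from 28 and changes the arene protection so that the end game needs fluoride only. Commercial 2-bromobenzene-1,4-diol F4 would be silylated (TBSCl, imidazole, DMF) to 2-bromo-1,4-bis(tert-butyldimethylsilyloxy)benzene F5. Bromine–lithium exchange (n-BuLi, THF, −78 °C, kept cold to avoid oxygen-to-carbon silyl migration) gives [2,5-bis(tert-butyldimethylsilyloxy)phenyl]lithium F6. Used in excess on 28 at −78 °C, F6 forms lithium carboxylate 32, then the dilithium hemiaminal F7, and after a pH 4 quench the tris-silyl keto acid F8. Bu4NF buffered with AcOH (or HF·pyridine) in THF at 0 °C → rt would remove all three silyl groups under near-neutral conditions, and the route comes back at target 35.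

Step 7 (dibromocarbene addition under two-phase hydroxide). Hydroxide may hydrolyse the methyl ester, or the enol ether may be hydrated, before carbene capture occurs. The fallback sets out from 15, avoids base altogether and merges steps 7 and 8. Thermal carbene transfer from PhHgCBr3 (divalent mercury) in benzene at 80 °C should give adduct 16. At that temperature part or all of 16 is expected to ionise and collapse with its own bromide to the allylic α-bromo ether, methyl (7S)-2,3-dibromo-7-{2-[methoxy(methyl)amino]-2-oxoethyl}-2,5,6,7-tetrahydrooxepine-7-carboxylate F9. Addition of AgOAc and NaOAc to the same flask would open any remaining 16 and exchange the C2 bromide of F9 for acetate, and the route comes back at 18.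

**Further compounds**
F1 | step 16 | tert-butyl (S,E)-3-[5-(tert-butyldimethylsilyloxy)-4-methylpent-3-en-1-yl]-7-{2-[methoxy(methyl)amino]-2-oxoethyl}-2,5,6,7-tetrahydrooxepine-7-carboxylate | C/C(=C\CCC1=CCC[C@](CC(=O)N(C)OC)(C(=O)OC(C)(C)C)OC1)CO[Si](C)(C)C(C)(C)C
F2 | step 16 | lithium hemiaminal from F1 and 31 (new carbinol centre undefined) | C/C(=C\CCC1=CCC[C@](CC(O[Li])(N(C)OC)c2cc(OCOC)ccc2OCOC)(C(=O)OC(C)(C)C)OC1)CO[Si](C)(C)C(C)(C)C
F3 | step 16 | tert-butyl (S,E)-7-{2-[2,5-bis(methoxymethoxy)phenyl]-2-oxoethyl}-3-[5-(tert-butyldimethylsilyloxy)-4-methylpent-3-en-1-yl]-2,5,6,7-tetrahydrooxepine-7-carboxylate | C/C(=C\CCC1=CCC[C@](CC(=O)c2cc(OCOC)ccc2OCOC)(C(=O)OC(C)(C)C)OC1)CO[Si](C)(C)C(C)(C)C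
F4 | step 17 | 2-bromobenzene-1,4-diol | Oc1ccc(O)c(Br)c1
F5 | step 17 | 2-bromo-1,4-bis(tert-butyldimethylsilyloxy)benzene | CC(C)(C)[Si](C)(C)Oc1ccc(O[Si](C)(C)C(C)(C)C)c(Br)c1
F6 | step 17 | [2,5-bis(tert-butyldimethylsilyloxy)phenyl]lithium | CC(C)(C)[Si](C)(C)Oc1ccc(O[Si](C)(C)C(C)(C)C)c([Li])c1
F7 | step 17 | dilithium hemiaminal carboxylate from 32 and F6 (new carbinol centre undefined) | C/C(=C\CCC1=CCC[C@](CC(O[Li])(N(C)OC)c2cc(O[Si](C)(C)C(C)(C)C)ccc2O[Si](C)(C)C(C)(C)C)(C(=O)O[Li])OC1)CO[Si](C)(C)C(C)(C)C
F8 | step 17 | (S,E)-7-{2-[2,5-bis(tert-butyldimethylsilyloxy)phenyl]-2-oxoethyl}-3-[5-(tert-butyldimethylsilyloxy)-4-methylpent-3-en-1-yl]-2,5,6,7-tetrahydrooxepine-7-carboxylic acid | C/C(=C\CCC1=CCC[C@](CC(=O)c2cc(O[Si](C)(C)C(C)(C)C)ccc2O[Si](C)(C)C(C)(C)C)(C(=O)O)OC1)CO[Si](C)(C)C(C)(C)C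
F9 | step 7 | methyl (7S)-2,3-dibromo-7-{2-[methoxy(methyl)amino]-2-oxoethyl}-2,5,6,7-tetrahydrooxepine-7-carboxylate (both C2 epimers) | BrC1=CCC[C@](CC(=O)N(C)OC)(C(=O)OC)OC1Br
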